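6 questions stand here, yet they come down to 3 numbers: the fraction of L left in beta, theta and zeta at 3.0 d. What leaves L ends mostly as D, and Q reads small, so the fraction left tells you who leads and by how much.

| flask | L | J | X | remark | time |
|---|---|---|---|---|---|
| autumn | 0.058 M | 0.0464 M | 0.069 M | run made earlier |  |
| noon | 0.058 M | 0.0464 M | 0.58 M | run made earlier |  |
| beta | 0.058 M | 0.0464 M | 0.120 M |  | 3.0 d |
| theta | 0.058 M | 0.0464 M | 0.290 M |  | 3.0 d |
| zeta | 0.058 M | 0.0464 M | 0.730 M |  | 3.0 d |

| run | time / d | Z / % | L / % | G / % | D / % | Q / % |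
|---|---|---|---|---|---|---|
| autumn | 0.250 | 0 | 96 | 0 | 2 | 0 |
| autumn | 0.417 | 0 | 94 | 2 | 2 | 0 |
| autumn | 0.625 | 0 | 96 | 0 | 7 | 0 |
| autumn | 1.04 | 0 | 89 | 2 | 7 | 0 |
| autumn | 1.67 | 3 | 85 | 3 | 21 | 0 |
| autumn | 3.00 | 2 | 73 | 1 | 24 | 4 |
| noon | 0.208 | 0 | 87 | 0 | 12 | 1 |
| noon | 0.625 | 3 | 69 | 0 | 28 | 0 |
| noon | 1.04 | 0 | 57 | 0 | 43 | 1 |
| noon | 1.67 | 0 | 38 | 3 | 62 | 1 |
| noon | 2.50 | 0 | 24 | 0 | 72 | 2 |
| noon | 3.00 | 2 | 19 | 0 | 81 | 2 |

(scatter of a reading: 2 percentage points)

1. which of these there is most of at the end, counted by the L in it, beta (Q / D / L / Z)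
2. which of these there is most of at the end, counted by the L in it, theta (Q / D / L / Z)
3. which of these there is most of at the end, counted by the L in it, zeta (Q / D / L / Z)
4. the largest of these amounts at the end, in percent of the L charged, beta
5. the largest of these amounts at the end, in percent of the L charged, theta
6. the largest of these amounts at the end, in percent of the L charged, zeta

- what was read earlier has a scatter of 2 percentage points, one standard deviation
- candidate steps: X + Z -> D; Z -> Q; L <-> Z; J + Z <-> G

Carry the e-fold time τ of L: the time divided by the natural logarithm of the inverse fraction left. Treat L as pseudo-first-order, with c_X as charged, so that each flask has one τ. c_J and c_L are the same in every run, so time and c_X are the settings to turn.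

Turn time first. By hand, τ should stay put along a run, and in noon it does within the scatter: 1.85 d from the reading at 1.04 d, 1.81 d from the one at 3.00 d.

Turn c_X next. The last autumn reading, with its scatter, gives 9.53 d. If τ went as one over c_X, it would shrink as fast as c_X grows, but it shrinks by a factor 5.27, less than the 8.41 of c_X. The candidate steps suggest why: L passes to Z and back while X catches Z, so a fixed wait and a wait that shrinks with c_X add up. Write τ = a + b/c_X. The two runs give b = 871 M·min and a = 0.763 d.

| flask | c_X | τ | L left | rest |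
|---|---|---|---|---|
| beta | 0.120 M | 5.81 d | 59.6% | 40.4% |
| theta | 0.290 M | 2.85 d | 34.9% | 65.1% |
| zeta | 0.730 M | 1.59 d | 15.2% | 84.8% |

The e-fold time of L in zeta, 1.59 d, is the number to keep. Take from each rest the Q read at the end of the earlier runs, 2% to 4%. Your reckoning then has L leading in beta at 59.6%, D in theta at about 62.1%, and D in zeta at about 81.8%.

The forecast, reasoning that “L forms Z reversibly, and X traps Z as D”, names the same leaders with slightly different figures: L at 61% in beta, D at 60% in theta, D at 83% in zeta.

The flask gives L at 60.9% in beta, D at 61.2% in theta, D at 84.2% in zeta.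

    X + Z → D (k = 32.0 L mol⁻¹ h⁻¹)
    Z → Q (k = 0.360 h⁻¹)
    L ⇌ Z (K = 0.00200, k = 0.0660 h⁻¹)
    J + Z ⇌ G (K = 7.20 L mol⁻¹, k = 73.0 L mol⁻¹ h⁻¹)

Your τ runs from 5.81 d in beta down to 1.59 d in zeta. The difference in c_X is the main reason for the D that zeta reaches: take it away and the D of zeta falls from 84.2% to 35.3%. Now read zeta early, at 20 h. The same τ leaves 59.2% of L, and the computed flask holds 57.9%.

(The readings were computed on assumed constants, noise included.)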